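## The problem

Numbering used throughout: octalin C1–C8a. C1 bears the pentadienoic acid C1′–C5′ through C5′, C2 bears the but-2-en-2-yl group C1″–C4″ through C2″, C3 and C8 each bear a methyl group, and C7 bears the sulfate. Ring A is C1–C2–C3–C4–C4a–C8a with C3=C4, and ring B is C4a–C5–C6–C7–C8–C8a.

The rings are cis-fused, and six contiguous stereocentres (C1, C2, C4a, C7, C8, C8a) must be related to one another. The hydrogens at C2, C4a, C8a, C8 and C7 lie on one face and H–C1 lies on the other, so ring B is all-cis and the ring A substituents alternate.

This is the pattern of an exo (cis-fusing) triene cycloaddition, whereas the usually preferred endo mode gives the trans-fused series.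

C7 and C8 could be corrected through a C7 ketone, and C1 could be corrected through an aldehyde, because its natural configuration is the all-equatorial one. C2, C4a and C8a cannot be corrected and must be set together.

The E-trisubstituted butenyl olefin needs a defined origin. H–C2 is doubly allylic, and the secondary sulfate and the dienoic acid tolerate neither strong acid nor forcing conditions, so they come last.

The feature that opens the plan is this. C2 and C4a, 1,4 across ring A, carry C2″ and C5 on the same face. C8 on C8a lies on that face too, and C5′ on C1 lies on the opposite one. Joining C2″ to C5 by a double bond turns ring A into a bicyclo[2.2.2]octene. Its six-membered ring C4–C3–C2–C2″–C5–C4a, with methyl groups on C3 and C2″ and oxygen on C4, is 2,4-dimethylphenol (8).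

## Retrosynthesis

**End game, 25 back to 17.** The S–O bond, the ester and the C4′=C5′ bond are cut, giving the chain 25 ⇐ 24 ⇐ 23 ⇐ 22 ⇐ aldehyde 19 + phosphonate 20, and 19 ⇐ ester 17. This keeps the sulfate and the dienoate out of all C–C bond work on the core. C1 is not at risk in 19, because its configuration is the thermodynamic one. The forward reactions need only E selectivity and mildness.

**Ring B and the butenyl group, 17 back to 14.** One unsaturation is added (C5=C6, 15) and C4 is carried as an enol triflate (16, 15). Then C5=C6 and C2″=C3″ are cut and rejoined crosswise as C5=C2″ and C6=C3″. This retro ring-rearrangement metathesis leads to the isomeric bicyclo[2.2.2]octadiene 14. A cut at C5=C6 alone would leave the cis-1,4 relation C2/C4a and the E olefin as separate problems. The crosswise cut stores both in one bridge. The forward reaction must open only the C5=C2″ bridge and cap C2″ with E geometry.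

**The masked ring A olefin, 14 back to 10.** C4–OTf goes back to the ketone 12 (⇐ acid 11), and H–C3 goes back to a C3–O bond in the keto lactone 10. In the bicycle C4a is a bridgehead, so the ketone can enolise only towards C3. The regiochemical problem of the open octalone does not arise. The C3–O bond is α to the ketone and is therefore cleaved reductively.

**The core, 10 back to 7 + 8.** C1–C2 and C4a–C8a are cut (retro-[4+2]) to give the 6-acyloxycyclohexadienone 9. The C3–O bond is then cut to give the acid 7 and the phenol 8. The same two σ-bonds are made in the biomimetic route. Here the diene is locked s-cis in a ring, and a three-atom temporary tether dictates both regiochemistry and the exo-type outcome. Four ring stereocentres, three rings and eight carbons of a commodity phenol come in one operation from an acyclic acid.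

**The acid, 7 back to 1 + 2 + 6.** C1=C8a is cut (cross metathesis of 5 with acrylic acid 6), and C7–C8 is cut (anti-crotylation of crotonaldehyde 1 with 2, through 3 and 4). Crotonaldehyde supplies C7, C6 and also the C3″–C4″ ethylidene that the metathesis later moves onto C2″.

## Roads not taken

**Alternative 1:** This is the obvious, biomimetic cut of C1–C2 and C4a–C8a in the octalin itself, an intramolecular Diels–Alder reaction of the linear hexaenoate A1 that closes both rings at once. The target needs the exo, cis-fusing mode, while E,E,E-decatrienes with a terminal acceptor favour the endo, trans-fusing mode both thermally and under Lewis acids. A1 holds two trienes and therefore several diene/dienophile pairings. Only the allylic centre C8 could steer the facial choice. The sensitive polyene also has to be built in a long linear sequence. The chosen plan makes the same bonds on a cyclic diene, where the tether rather than an endo/exo preference decides.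

**Alternative 2:** Here C4a–C5 is cut and C3–C7 is rejoined, which is an anionic oxy-Cope rearrangement of the vinyl carbinol A2. The cis fusion, C3=C4 and a C7 ketone would all result, and the reaction type is well precedented. A2, however, needs the butenyl group on the bridge carbon next to the methyl-bearing bridgehead and turned away from the etheno bridge. The ortho and endo rules of cyclohexadienone cycloadditions fail on one count or the other. A lactone tether sets C1 wrongly, so the Z acid A3 and a late epimerisation at C1 would be needed. A3 is achiral, so the series is racemic and needs a resolution, and C7 and C8 remain to be set.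

**Alternative 3:** Here C4a–C5 and C8–C8a are cut, which is an intermolecular quinone Diels–Alder reaction that builds ring B onto ring A and gives the cis-fused enedione A4. The endo rule would set C4a, C8a and C8 correctly. The butenyl group would then have to enter at C2 from the concave face. Two ring A carbonyl groups would have to be removed. The C4 ketone has two tertiary α-carbons, so the position of C3=C4 is not secured. C4a stays epimerisable next to a ketone through many steps.

Key step: step 4

Assumption: 25 is handled as the free acid form that is drawn (released from its salt in the last operation), and the sense of induction of the phosphoric acid in step 1 is taken from its behaviour with related aldehydes, the antipode being used if it proves opposite.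

## Steps

Step 1
Reactants: 1 (E)-but-2-enal; 2 (E)-crotylboronic acid pinacol ester
Product: 4 (3S,4R,5E)-3-methylhepta-1,5-dien-4-ol, via pinacol borate 3 (not isolated)
Conditions: (S)-3,3′-bis(2,4,6-triisopropylphenyl)-1,1′-binaphthyl-2,2′-diyl hydrogen phosphate (5 mol %), toluene, −30 °C; aq. NaHCO3 work-up
Reagents that add atoms: none
Why: Phosphoric-acid-catalysed crotylboration through a closed chair transition state; the E-crotyl group gives the anti relation C7/C8 (cis once both lie on ring B), and the catalyst, hydrogen-bonded to a boronate oxygen, selects the aldehyde face and so fixes both centres absolutely.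

Step 2
Reactants: 4 (3S,4R,5E)-3-methylhepta-1,5-dien-4-ol
Product: 5 tert-butyldimethylsilyl ether of 4
Conditions: TBSCl, imidazole, DMF, rt
Reagents that add atoms: tert-butyldimethylsilyl chloride, CC(C)(C)[Si](C)(C)Cl
Why: Standard silylation of a secondary alcohol; the ether should survive oxidant, SmI2, amide bases, metathesis, formate reduction and DIBAL-H, and its bulk slows metathesis at the neighbouring propenyl group.

Step 3
Reactants: 5 silyl ether; 6 acrylic acid
Product: 7 (2E,4S,5R,6E)-5-[(tert-butyldimethylsilyl)oxy]-4-methylocta-2,6-dienoic acid
Conditions: second-generation Hoveyda–Grubbs catalyst (5 mol %), CH2Cl2, 40 °C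
Reagents that add atoms: none
Why: Olefin cross metathesis; the monosubstituted olefin of 5 pairs with the electron-poor acrylic acid, while the 1,2-disubstituted propenyl group next to the silyloxy carbon reacts much more slowly, and the enoic acid forms as the E isomer.

Step 4
Reactants: 7 dienoic acid; 8 2,4-dimethylphenol
Product: 10 tricyclic keto lactone (bicyclo[2.2.2]oct-5-en-2-one with bridgeheads C2 and C4a; γ-lactone C3–O–C5′(=O)–C1 over the keto bridge; C8 side chain on C8a over the etheno bridge), via acyloxydienone 9 (not isolated)
Conditions: Pb(OAc)4 (1.1 equiv), 7 (3 equiv, excess recovered by base extraction), CH2Cl2, 0 °C to rt; filtration; then toluene, 110 °C; chromatography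
Reagents that add atoms: none
Why: Ligand exchange on tetravalent lead gives an aryloxy-lead carboxylate that passes its carboxylate to the methyl-bearing ortho carbon C3 within the coordination sphere (Wessely oxidation in its variant with unsaturated acids); the dienone 9 cannot rearomatise and on heating its diene C4a=C5–C2″=C2 adds suprafacially to the enoate C1=C8a in an intramolecular [4+2] cycloaddition, the closest known case being the same tandem with simple acrylic acids. The three-atom tether C3–O–C5′ allows only the pairing C1–C2 and C8a–C4a, so the lactone closes as a five-membered ring fused at C2–C3 (the reverse pairing would need a bridged lactone) and the two new six-membered rings arise as the bicyclo[2.2.2]octene. C2 and C4a are set by suprafacial addition across the cyclic diene, which puts C2″ and C5 on one face of the future ring A. C1 is set by the tether, which holds C5′ over the keto bridge, and C8a by the E geometry of the enoate, which places C8 over the etheno bridge and trans to C5′; this is the relation found in 25. C3 is formed without control, and because the dienophile can reach only the face that carries the ester oxygen, the (S)-epimer of 9 gives 10 while the (R)-epimer cyclises in the opposite core sense; since C7 and C8 are fixed the two outcomes are diastereomeric and separable on silica, and at most half of 9 can end as 10. The step further needs attack at the methyl-bearing ortho carbon rather than at the para or free ortho carbon (inner-sphere delivery from lead), transfer of the carboxylate of 7 rather than acetate (excess 7), and the enoate rather than the propenyl group as dienophile (activation and tether length).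

Step 5
Reactants: 10 tricyclic keto lactone
Product: 11 bicyclic keto acid (C3–H, either configuration; C1 carboxylic acid)
Conditions: SmI2 (2.5 equiv), THF–MeOH, −78 °C
Reagents that add atoms: none
Why: Reduction of an α-acyloxy ketone by divalent samarium; the ketyl/enolate expels the carboxylate, which removes the tether, frees C5′ as the acid and erases the uncontrolled centre C3, whose new configuration is of no consequence.

Step 6
Reactants: 11 bicyclic keto acid
Product: 12 methyl ester of 11
Conditions: MeI, K2CO3, DMF, rt
Reagents that add atoms: iodomethane, CI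
Why: O-alkylation of the carboxylate; the base is too weak to enolise the ester, and epimerisation at C3 does not matter.

Step 7
Reactants: 12 keto ester
Product: 14 bicyclo[2.2.2]octadienyl triflate (C3(CH3)=C4–OTf), via potassium enolate 13 (not isolated)
Conditions: KHMDS (1.05 equiv), THF, −78 °C; PhNTf2, −78 °C to 0 °C
Reagents that add atoms: N-phenylbis(trifluoromethanesulfonimide), O=S(=O)(N(c1ccccc1)S(=O)(=O)C(F)(F)F)C(F)(F)F
Why: Enol triflate formation; by Bredt's rule the bridgehead C4a cannot enolise, so the ketone (more acidic than the ester) gives only the C3=C4 enolate, as used for bicyclo[2.2.2]octadiene ligands. The tetrasubstituted, electron-poor triflate masks the future ring A olefin.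

Step 8
Reactants: 14 bicyclo[2.2.2]octadienyl triflate
Product: 15 cis-1,2,4a,7,8,8a-hexahydronaphthalene (C5=C6, C4–OTf, E-butenyl at C2, all stereocentres as in 25)
Conditions: second-generation Hoveyda–Grubbs catalyst (10 mol %), (Z)-but-2-ene (excess), toluene, 60–80 °C
Reagents that add atoms: none
Why: Proposed new method: ring-rearrangement metathesis is known for bicyclo[2.2.2]octenes with a disubstituted etheno bridge but not a trisubstituted one; the ruthenium ethylidene (kept up by but-2-ene and by the propenyl end of 14) should add to C5=C2″ with its carbon on the more substituted C2″ and the metal on C5, the usual regiochemistry for trisubstituted olefins, driven by release of the strain of the bicyclooctadiene. The C5 alkylidene then closes ring B (six-membered, cis-fused) on the propenyl group that step 4 placed over this bridge and regenerates the ethylidene, while the enol triflate olefin stays inert, so that 14 is isomerised to 15. In the metallacyclobutane the ethylidene methyl should turn away from the bridgehead C2 and towards C1″, which gives the E-butenyl group, also the more stable isomer.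

Step 9
Reactants: 15 hexahydronaphthalene
Product: 16 cis-octalin triflate (C5–C6 saturated)
Conditions: 2-nitrobenzenesulfonohydrazide, Et3N, CH2Cl2, rt
Reagents that add atoms: none
Why: Diimide reduction by concerted syn transfer of H2; its rate falls steeply with substitution, so the cis-disubstituted C5=C6 should react before the trisubstituted butenyl and the tetrasubstituted enol triflate olefins. This also removes the skipped diene before palladium is used.

Step 10
Reactants: 16 octalin triflate
Product: 17 methyl (1S,2S,4aS,7R,8S,8aS)-2-[(E)-but-2-en-2-yl]-7-silyloxy-3,8-dimethyl-octalin-1-carboxylate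
Conditions: Pd(OAc)2 (5 mol %), PPh3 (10 mol %), HCO2H, Et3N, DMF, 60 °C
Reagents that add atoms: none
Why: Palladium-catalysed formate reduction of an enol triflate (oxidative addition to zerovalent palladium, formate exchange, loss of CO2, reductive elimination); hydrogen replaces OTf at C4 with the olefin fixed at C3=C4.

Step 11
Reactants: 17 methyl ester
Product: 19 C1 carbaldehyde, via aluminium hemiacetal 18 (not isolated)
Conditions: DIBAL-H (1.1 equiv), CH2Cl2, −78 °C; aq. Rochelle salt
Reagents that add atoms: none
Why: Partial reduction of an ester; the hindered tetrahedral aluminium hemiacetal should persist at −78 °C and collapse only on work-up. C1 is safe because its configuration, trans to both neighbours, is the equatorial and more stable one.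

Step 12
Reactants: 19 aldehyde; 20 triethyl 4-phosphonocrotonate
Product: 22 ethyl (2E,4E)-dienoate, via lithio phosphonate 21 (not isolated)
Conditions: LiHMDS, THF, −78 °C; then 19, −78 °C to 0 °C
Reagents that add atoms: none
Why: Vinylogous Horner–Wadsworth–Emmons olefination; the stabilised allylic phosphonate anion reacts at its α-carbon and gives the new C4′=C5′ bond with E geometry, while the crotonate olefin stays E.

Step 13
Reactants: 22 silyl ether dienoate
Product: 23 C7 alcohol
Conditions: HF·pyridine, THF, 0 °C to rt
Reagents that add atoms: none
Why: Fluoride-driven desilylation in a buffered medium that is neither basic enough to touch the dienoate nor acidic enough to protonate the trisubstituted olefins or move the doubly allylic H–C2.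

Step 14
Reactants: 23 alcohol
Product: 24 C7 hydrogen sulfate (ethyl ester; isolated as pyridinium salt)
Conditions: SO3·pyridine, pyridine, 40 °C
Reagents that add atoms: sulfur trioxide–pyridine complex, O=S(=O)([O-])[n+]1ccccc1
Why: O-sulfation of the only hydroxyl group with a mild SO3 donor; the C–O bond is not touched, so C7 keeps its configuration.

Step 15
Reactants: 24 sulfate ester
Product: 25 target, (2E,4E)-5-[(1S,2S,4aS,7R,8S,8aR)-2-[(E)-but-2-en-2-yl]-3,8-dimethyl-7-(sulfooxy)-1,2,4a,5,6,7,8,8a-octahydronaphthalen-1-yl]penta-2,4-dienoic acid
Conditions: LiOH, THF–MeOH–H2O, rt; cold 1 M HCl to pH 2, rapid extraction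
Reagents that add atoms: lithium hydroxide, [Li+].[OH-]
Why: Saponification by acyl–oxygen cleavage; the sulfate monoester anion resists hydroxide, and short, cold acidification gives the free acid form.

## Compound list

1 | (E)-but-2-enal | C/C=C/C=O | starting material
2 | 2-[(E)-but-2-en-1-yl]-4,4,5,5-tetramethyl-1,3,2-dioxaborolane | C/C=C/CB1OC(C)(C)C(C)(C)O1 | starting material
3 | pinacol borate of 4 | C/C=C/[C@@H](OB1OC(C)(C)C(C)(C)O1)[C@@H](C)C=C | intermediate
4 | (3S,4R,5E)-3-methylhepta-1,5-dien-4-ol | C/C=C/[C@@H](O)[C@@H](C)C=C | intermediate
5 | tert-butyldimethylsilyl ether of 4 | C/C=C/[C@@H](O[Si](C)(C)C(C)(C)C)[C@@H](C)C=C | intermediate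
6 | acrylic acid | C=CC(=O)O | starting material
7 | (2E,4S,5R,6E)-5-[(tert-butyldimethylsilyl)oxy]-4-methylocta-2,6-dienoic acid | C/C=C/[C@@H](O[Si](C)(C)C(C)(C)C)[C@@H](C)/C=C/C(=O)O | intermediate
8 | 2,4-dimethylphenol | Cc1ccc(O)c(C)c1 | starting material
9 | 1,3-dimethyl-6-oxocyclohexa-2,4-dien-1-yl ester of 7 (both epimers at the ring carbon that is C3) | C/C=C/[C@@H](O[Si](C)(C)C(C)(C)C)[C@@H](C)/C=C/C(=O)OC1(C)C=C(C)C=CC1=O | intermediate
10 | tricyclic keto lactone (lactone over the keto bridge, side chain over the etheno bridge) | C/C=C/[C@@H](O[Si](C)(C)C(C)(C)C)[C@@H](C)[C@@H]1[C@@H]2C=C(C)[C@H]([C@H]1C(=O)O3)[C@@]3(C)C2=O | intermediate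
11 | bicyclo[2.2.2]octenone carboxylic acid (C3 undefined) | C/C=C/[C@@H](O[Si](C)(C)C(C)(C)C)[C@@H](C)[C@@H]1[C@@H]2C=C(C)[C@H]([C@H]1C(=O)O)C(C)C2=O | intermediate
12 | methyl ester of 11 | C/C=C/[C@@H](O[Si](C)(C)C(C)(C)C)[C@@H](C)[C@@H]1[C@@H]2C=C(C)[C@H]([C@H]1C(=O)OC)C(C)C2=O | intermediate
13 | potassium C3=C4 enolate of 12 | C/C=C/[C@@H](O[Si](C)(C)C(C)(C)C)[C@@H](C)[C@@H]1[C@@H]2C=C(C)[C@H]([C@H]1C(=O)OC)C(C)=C2[O-].[K+] | intermediate
14 | bicyclo[2.2.2]octadienyl triflate | C/C=C/[C@@H](O[Si](C)(C)C(C)(C)C)[C@@H](C)[C@@H]1[C@@H]2C=C(C)[C@H]([C@H]1C(=O)OC)C(C)=C2OS(=O)(=O)C(F)(F)F | intermediate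
15 | cis-hexahydronaphthalene triflate with E-butenyl group | C/C=C(\C)[C@H]1C(C)=C(OS(=O)(=O)C(F)(F)F)[C@H]2C=C[C@@H](O[Si](C)(C)C(C)(C)C)[C@@H](C)[C@H]2[C@@H]1C(=O)OC | intermediate
16 | cis-octalin triflate | C/C=C(\C)[C@H]1C(C)=C(OS(=O)(=O)C(F)(F)F)[C@H]2CC[C@@H](O[Si](C)(C)C(C)(C)C)[C@@H](C)[C@H]2[C@@H]1C(=O)OC | intermediate
17 | cis-octalin methyl ester | C/C=C(\C)[C@H]1C(C)=C[C@H]2CC[C@@H](O[Si](C)(C)C(C)(C)C)[C@@H](C)[C@H]2[C@@H]1C(=O)OC | intermediate
18 | diisobutylaluminium hemiacetal of 17 | C/C=C(\C)[C@H]1C(C)=C[C@H]2CC[C@@H](O[Si](C)(C)C(C)(C)C)[C@@H](C)[C@H]2[C@@H]1C(OC)O[Al](CC(C)C)CC(C)C | intermediate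
19 | cis-octalin-1-carbaldehyde | C/C=C(\C)[C@H]1C(C)=C[C@H]2CC[C@@H](O[Si](C)(C)C(C)(C)C)[C@@H](C)[C@H]2[C@@H]1C=O | intermediate
20 | triethyl 4-phosphonocrotonate | CCOC(=O)/C=C/CP(=O)(OCC)OCC | starting material
21 | lithium salt of 20 | CCOC(=O)/C=C/[CH-]P(=O)(OCC)OCC.[Li+] | intermediate
22 | ethyl (2E,4E)-dienoate, C7 silyl ether | C/C=C(\C)[C@H]1C(C)=C[C@H]2CC[C@@H](O[Si](C)(C)C(C)(C)C)[C@@H](C)[C@H]2[C@@H]1/C=C/C=C/C(=O)OCC | intermediate
23 | ethyl (2E,4E)-dienoate, C7 alcohol | C/C=C(\C)[C@H]1C(C)=C[C@H]2CC[C@@H](O)[C@@H](C)[C@H]2[C@@H]1/C=C/C=C/C(=O)OCC | intermediate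
24 | ethyl (2E,4E)-dienoate, C7 hydrogen sulfate | C/C=C(\C)[C@H]1C(C)=C[C@H]2CC[C@@H](OS(=O)(=O)O)[C@@H](C)[C@H]2[C@@H]1/C=C/C=C/C(=O)OCC | intermediate
25 | CNP0450810.8 | C/C=C(\C)[C@H]1C(C)=C[C@H]2CC[C@@H](OS(=O)(=O)O)[C@@H](C)[C@H]2[C@@H]1/C=C/C=C/C(=O)O | target

## Step count and least certain steps

Total step count: 15. Longest linear sequence: 15 steps (1 to 25).

**Step 8.**
- **Risk:** The catalyst may only shuttle between propenyl groups (degenerate exchange, intermolecular coupling) without opening the hindered trisubstituted bridge. Capping of C2″ may also proceed with poor geometric control, which secondary metathesis cannot repair at a trisubstituted olefin.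
- **Fallback (known chemistry, from 14 back to 15):** Catalytic OsO4/NMO followed by NaIO4 should cleave the strained, most electron-rich olefin C5=C2″ to the keto aldehyde F1. Methylenetriphenylphosphorane takes only the aldehyde and gives the vinyl compound F2. Ordinary ring-closing metathesis of the vinyl and propenyl groups (second-generation Grubbs catalyst) gives the acetyl hexahydronaphthalene F3. Addition of [1-(trimethylsilyl)ethyl]magnesium chloride with CeCl3 gives the β-hydroxysilanes F4. Their two diastereomers are separated and eliminated, one with KH (syn) and the other with BF3·OEt2 (anti), so that both converge on the E olefin of 15 (Peterson olefination).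

**Step 4 (key step).**
- **Risk:** Acyloxy transfer may go to the para or the free ortho carbon. Acetate may be transferred in place of the carboxylate of 7. The acyloxy group may shift sigmatropically to the para carbon on heating. In any case the C3 epimer that cyclises in the wrong core sense is lost.
- **Fallback (from 7 back to 9 as a single epimer):** Racemic 2,4-dimethylcyclohex-2-en-1-one F5 is converted with KHMDS into its extended dienolate. This is hydroxylated at the α-carbon with an enantiopure (camphorsulfonyl)oxaziridine to the β,γ-unsaturated ketol F6. Esterification with 7 (2,4,6-trichlorobenzoyl chloride, Et3N, DMAP) gives the ester F7, from which the minor diastereomer is removed. Dehydrogenation with 2-iodoxybenzoic acid (DMSO–toluene, 70–80 °C) gives only the (S)-epimer of 9, which cyclises to 10.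

**Step 11.**
- **Risk:** The aluminium hemiacetal may collapse early, followed by over-reduction, or conversion of the hindered ester may be incomplete.
- **Fallback (from 17 back to 19):** Full reduction with excess DIBAL-H gives the primary alcohol F8, which is oxidised with Dess–Martin periodinane.

**Step 15.**
- **Risk:** The axial secondary sulfate may undergo solvolysis or elimination during acidification, and the conjugated ester may saponify slowly.
- **Fallback (from 23 back to 25):** The ester is saponified first to the hydroxy acid F9. The hydroxyl group is then sulfated with SO3·pyridine, any acyl sulfate being hydrolysed in the bicarbonate work-up. The salt is converted into 25 on a cold acidic ion-exchange resin, so that the sulfate never meets mineral acid.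

## Further compounds

F1 | step 8 | keto aldehyde (C2 acetyl, C4a formyl) | CC(=O)[C@H]1C(C)=C(OS(=O)(=O)C(F)(F)F)[C@@H](C=O)[C@H]([C@@H]1C(=O)OC)[C@H](C)[C@H](O[Si](C)(C)C(C)(C)C)/C=C/C
F2 | step 8 | vinyl compound (C2 acetyl, C4a vinyl) | CC(=O)[C@H]1C(C)=C(OS(=O)(=O)C(F)(F)F)[C@@H](C=C)[C@H]([C@@H]1C(=O)OC)[C@H](C)[C@H](O[Si](C)(C)C(C)(C)C)/C=C/C
F3 | step 8 | acetyl hexahydronaphthalene | CC(=O)[C@H]1C(C)=C(OS(=O)(=O)C(F)(F)F)[C@H]2C=C[C@@H](O[Si](C)(C)C(C)(C)C)[C@@H](C)[C@H]2[C@@H]1C(=O)OC
F4 | step 8 | β-hydroxysilanes (two new centres undefined) | CC([Si](C)(C)C)C(C)(O)[C@H]1C(C)=C(OS(=O)(=O)C(F)(F)F)[C@H]2C=C[C@@H](O[Si](C)(C)C(C)(C)C)[C@@H](C)[C@H]2[C@@H]1C(=O)OC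
F5 | step 4 | 2,4-dimethylcyclohex-2-en-1-one (racemic) | CC1=CC(C)CCC1=O
F6 | step 4 | (S)-2-hydroxy-2,4-dimethylcyclohex-3-en-1-one | CC1=C[C@](C)(O)C(=O)CC1
F7 | step 4 | ester of F6 with 7 | C/C=C/[C@@H](O[Si](C)(C)C(C)(C)C)[C@@H](C)/C=C/C(=O)O[C@@]1(C)C=C(C)CCC1=O
F8 | step 11 | C1 hydroxymethyl octalin | C/C=C(\C)[C@H]1C(C)=C[C@H]2CC[C@@H](O[Si](C)(C)C(C)(C)C)[C@@H](C)[C@H]2[C@@H]1CO
F9 | step 15 | C7 hydroxy dienoic acid | C/C=C(\C)[C@H]1C(C)=C[C@H]2CC[C@@H](O)[C@@H](C)[C@H]2[C@@H]1/C=C/C=C/C(=O)O
A1 | alternative 1 | ethyl (2E,4E,6E,8S,9R,12E,14E,16E)-9-[(tert-butyldimethylsilyl)oxy]-8,14,16-trimethyloctadeca-2,4,6,12,14,16-hexaenoate | C/C=C(\C)/C=C(\C)/C=C/CC[C@@H](O[Si](C)(C)C(C)(C)C)[C@@H](C)/C=C/C=C/C=C/C(=O)OCC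
A2 | alternative 2 | 2-vinylbicyclo[2.2.2]oct-5-en-2-ol with bridgeheads C3 and C8a (vinyl over the etheno bridge, butenyl over the carbinol bridge) | C/C=C(\C)[C@@H]1[C@@H](CO[Si](C)(C)C(C)(C)C)[C@H]2C=C[C@]1(C)[C@](O)(C=C)[C@H]2C
A3 | alternative 2 | (2Z,4E)-4-methylhexa-2,4-dienoic acid | C/C=C(\C)/C=C\C(=O)O
A4 | alternative 3 | cis-fused enedione with C7 triisopropylsilyl enol ether | CC1=CC(=O)[C@@H]2[C@H](C)C(O[Si](C(C)C)(C(C)C)C(C)C)=CC[C@@H]2C1=O
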